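The 7-methoxychromone half is cut at C4–C4a and at O1–C2. Its ring A carries oxygen at C5, C7 and C8a, so it is a masked, threefold-symmetric phloroglucinol. The two cuts release phloroglucinol plus a C2–C3–C4 keto ester that already holds both aryl groups. One acid-free thermal condensation forms both bonds, closes the pyranone ring C and leaves 7-OH as the only unchelated hydroxyl for methylation. The precursor is an ethyl 2,3-diaryl-3-oxopropanoate with benzyl-masked phenols and a bromine para to the ortho benzyloxy group. The bromide later becomes the second flavone by carbonylative coupling with a 2-hydroxyacetophenone; neutral hydrogenolysis ends the route.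

Key step: step 5

Assumption: the target has no stereocentre and its SMILES defines no axis, so the hindered bond between C3 and its aryl group is treated as stereochemically unspecified.

Design remarks:
- The phenol ortho to the C3 attachment stays benzylated from before the acylation until the last step. A free hydroxyl there would lactonise onto the ester, trap the ketene, or later isomerise the chromone under base.
- The ethyl ester is kept because ethanol leaves the melt at once.
- Dry phloroglucinol is used in excess as both trap and flux.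
- The bromine sits between two C–H positions and is used directly in the carbonylation.
- The acetophenone partner fixes the oxygen pattern of the second ring A without any regioselective halogenation.

Step 1
Reactants: 1 2-hydroxyphenylacetic acid
Product: 2 2-(5-bromo-2-hydroxyphenyl)acetic acid
Conditions: NBS (1.0 equiv), MeCN, 0 °C to rt, dark; recrystallisation
Reagents that add atoms: N-bromosuccinimide, O=C1CCC(=O)N1Br
Why: Electrophilic aromatic bromination with NBS in acetonitrile is steered by the phenol to its open para position (C5), the remaining ortho site being the slower one, and the crystalline acid can be recrystallised free of minor isomers.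

Step 2
Reactants: 2 2-(5-bromo-2-hydroxyphenyl)acetic acid
Product: 3 ethyl 2-(5-bromo-2-hydroxyphenyl)acetate
Conditions: EtOH (solvent), cat. H2SO4, reflux; NaHCO3 before concentration
Reagents that add atoms: ethanol, CCO
Why: Fischer esterification in a large excess of ethanol drives the equilibrium to the ethyl ester and also reopens any 5-bromobenzofuran-2(3H)-one formed by lactonisation, provided the acid is neutralised before concentration.

Step 3
Reactants: 3 ethyl 2-(5-bromo-2-hydroxyphenyl)acetate
Product: 4 ethyl 2-[2-(benzyloxy)-5-bromophenyl]acetate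
Conditions: BnBr (1.1 equiv), K2CO3 (1.5 equiv), acetone, reflux
Reagents that add atoms: benzyl bromide, BrCc1ccccc1
Why: Williamson ether synthesis on the phenoxide caps the one nucleophile that could otherwise lactonise onto the ester or trap the ketene of step 5, with a group that neutral hydrogenolysis removes at the end.

Step 4
Reactants: 4 ethyl 2-[2-(benzyloxy)-5-bromophenyl]acetate; 5 4-(benzyloxy)benzoyl chloride
Product: 6 ethyl 2-[2-(benzyloxy)-5-bromophenyl]-3-[4-(benzyloxy)phenyl]-3-oxopropanoate (racemic)
Conditions: LiN(SiMe3)2 (2.2 equiv), THF, −78 °C; then 5 (1.05 equiv), −78 to −20 °C; aq NH4Cl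
Reagents that add atoms: none
Why: Crossed Claisen-type C-acylation of the lithiated arylacetate by an aroyl chloride, in which the second equivalent of base deprotonates the more acidic keto ester as it forms and so blocks proton exchange and double acylation, while the aryl bromide is inert to the amide base at −78 °C and the new centre is racemic and enolisable.

Step 5
Reactants: 6 ethyl 2-[2-(benzyloxy)-5-bromophenyl]-3-[4-(benzyloxy)phenyl]-3-oxopropanoate; 7 phloroglucinol (anhydrous)
Product: 10 3-[2-(benzyloxy)-5-bromophenyl]-2-[4-(benzyloxy)phenyl]-5,7-dihydroxychromen-4-one, via aroyl(aryl)ketene 8 (not isolated), via 2-acylphloroglucinol 9 (not isolated)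
Conditions: 7 (3 equiv, dried), neat melt, open vessel under N2 sweep, 240 °C (microwave or metal bath), 15–30 min; hot-water trituration to remove excess 7
Reagents that add atoms: none
Why: Above about 200 °C keto ester 6 loses ethanol through its enol to give aroyl(aryl)ketene 8, which the excess of molten 7 traps; O-acylation is reversible at this temperature because the aryl ester re-forms 8, whereas attack by a ring carbon is not, so the material drains into 2-acylphloroglucinol 9 and C4–C4a is set first, intermolecularly. The ring is then closed at O1–C2: a hydroxyl ortho to the new acyl group adds to the 4-(benzyloxy)phenyl ketone in a 6-exo-trig mode and the hemiketal loses water, which aromatises the pyranone and makes the closure irreversible. This is the Mentzer pyranone synthesis, the acid-free thermal relative of the Simonis chromone reaction, which is established for phloroglucinol and aroylacetates that carry a substituent at C2. No stereocentre is formed, and the racemic enolisable centre of 6 ends as the sp2 carbon C3. The selectivity that matters is chromone against coumarin: without acid the ketone is never activated for Pechmann-type attack by the arene, it is flanked by two aryl groups and deactivated by the para benzyloxy donor, and the equivalence of the three carbons and three hydroxyls of 7 removes any positional choice, while the excess of 7 suppresses a second annulation. Benzyl aryl ethers and the aryl bromide tolerate short exposure to this temperature, as in Conrad–Limpach and Gould–Jacobs closures run near 250 °C, and dry 7 plus the nitrogen sweep keeps water from hydrolysing and decarboxylating 6.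

Step 6
Reactants: 10 3-[2-(benzyloxy)-5-bromophenyl]-2-[4-(benzyloxy)phenyl]-5,7-dihydroxychromen-4-one
Product: 11 3-[2-(benzyloxy)-5-bromophenyl]-2-[4-(benzyloxy)phenyl]-5-hydroxy-7-methoxychromen-4-one
Conditions: MeI (1.1 equiv), K2CO3 (1.2 equiv), acetone, reflux
Reagents that add atoms: iodomethane, CI
Why: Williamson methylation with a weak base and about one equivalent of MeI touches only 7-OH, because 5-OH is tied to the C4 carbonyl by a hydrogen bond and is far less acidic and nucleophilic, as in the standard 7-O-alkylation of 5,7-dihydroxyflavones.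

Step 7
Reactants: 11 3-[2-(benzyloxy)-5-bromophenyl]-2-[4-(benzyloxy)phenyl]-5-hydroxy-7-methoxychromen-4-one
Product: 12 5-(benzyloxy)-3-[2-(benzyloxy)-5-bromophenyl]-2-[4-(benzyloxy)phenyl]-7-methoxychromen-4-one
Conditions: BnBr (2 equiv), K2CO3 (3 equiv), DMF, 70 °C
Reagents that add atoms: benzyl bromide, BrCc1ccccc1
Why: Williamson benzylation under forcing conditions (excess BnBr, DMF, heat) overcomes the chelation of 5-OH, and the cap is needed because a free phenoxide would compete with the hydroxyacetophenone for the acylpalladium species in step 9.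

Step 8
Reactants: 13 2,4,6-trihydroxyacetophenone
Product: 14 1-[2,4-bis(benzyloxy)-6-hydroxyphenyl]ethanone
Conditions: BnBr (2.05 equiv), K2CO3 (2.2 equiv), DMF, rt to 60 °C
Reagents that add atoms: benzyl bromide, BrCc1ccccc1
Why: Williamson benzylation with two equivalents of BnBr stops at the bis-ether because the last hydroxyl is hydrogen-bonded to the acetyl carbonyl, and this is exactly the free phenol that step 9 needs.

Step 9
Reactants: 12 5-(benzyloxy)-3-[2-(benzyloxy)-5-bromophenyl]-2-[4-(benzyloxy)phenyl]-7-methoxychromen-4-one; 14 1-[2,4-bis(benzyloxy)-6-hydroxyphenyl]ethanone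
Product: 17 5,7-bis(benzyloxy)-2-(4-(benzyloxy)-3-{5-(benzyloxy)-2-[4-(benzyloxy)phenyl]-7-methoxy-4-oxochromen-3-yl}phenyl)chromen-4-one, via aryl benzoate 15 (not isolated), via beta-diketone 16 (not isolated)
Conditions: 14 (1.5 equiv), Pd(OAc)2 (5 mol%), dppb (10 mol%), DBU (3 equiv), CO (10 bar), DMSO, 120 °C
Reagents that add atoms: carbon monoxide, [C-]#[O+]
Why: Known palladium-catalysed carbonylative flavone synthesis from aryl bromides and 2-hydroxyacetophenones: oxidative addition of the unhindered C–Br bond to zerovalent palladium, CO insertion and capture of the acylpalladium species by the phenoxide of 14 give ester 15, DBU then drives a Baker–Venkataraman acyl shift to diketone 16, and its phenol closes 6-exo-trig on the aryl ketone with loss of water.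

Step 10
Reactants: 17 5,7-bis(benzyloxy)-2-(4-(benzyloxy)-3-{5-(benzyloxy)-2-[4-(benzyloxy)phenyl]-7-methoxy-4-oxochromen-3-yl}phenyl)chromen-4-one
Product: 18 5,7-dihydroxy-2-{4-hydroxy-3-[5-hydroxy-2-(4-hydroxyphenyl)-7-methoxy-4-oxochromen-3-yl]phenyl}chromen-4-one (CNP0284832.0)
Conditions: H2 (1 atm), 10% Pd/C, THF–MeOH, rt; catalyst washed with warm THF–MeOH
Reagents that add atoms: none
Why: Catalytic hydrogenolysis cleaves all five benzyl aryl ethers under neutral conditions, leaves the methyl ether and both pyranone rings untouched, and avoids the base that could isomerise a 3-(2-hydroxyphenyl)chromone to an aroylbenzofuran.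

Compound list
1 | 2-hydroxyphenylacetic acid | OC(=O)Cc1ccccc1O | starting material
2 | 2-(5-bromo-2-hydroxyphenyl)acetic acid | OC(=O)Cc1cc(Br)ccc1O | intermediate
3 | ethyl 2-(5-bromo-2-hydroxyphenyl)acetate | CCOC(=O)Cc1cc(Br)ccc1O | intermediate
4 | ethyl 2-[2-(benzyloxy)-5-bromophenyl]acetate | CCOC(=O)Cc1cc(Br)ccc1OCc1ccccc1 | intermediate
5 | 4-(benzyloxy)benzoyl chloride | O=C(Cl)c1ccc(OCc2ccccc2)cc1 | starting material
6 | ethyl 2-[2-(benzyloxy)-5-bromophenyl]-3-[4-(benzyloxy)phenyl]-3-oxopropanoate (racemic, enolisable centre) | CCOC(=O)C(C(=O)c1ccc(OCc2ccccc2)cc1)c1cc(Br)ccc1OCc1ccccc1 | intermediate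
7 | phloroglucinol | Oc1cc(O)cc(O)c1 | starting material
8 | 2-[2-(benzyloxy)-5-bromophenyl]-3-[4-(benzyloxy)phenyl]-3-oxoprop-1-en-1-one (aroyl(aryl)ketene, not isolated) | O=C=C(C(=O)c1ccc(OCc2ccccc2)cc1)c1cc(Br)ccc1OCc1ccccc1 | intermediate
9 | 2-[2-(benzyloxy)-5-bromophenyl]-1-[4-(benzyloxy)phenyl]-3-(2,4,6-trihydroxyphenyl)propane-1,3-dione (racemic, not isolated) | O=C(c1ccc(OCc2ccccc2)cc1)C(C(=O)c1c(O)cc(O)cc1O)c1cc(Br)ccc1OCc1ccccc1 | intermediate
10 | 3-[2-(benzyloxy)-5-bromophenyl]-2-[4-(benzyloxy)phenyl]-5,7-dihydroxychromen-4-one | O=c1c(-c2cc(Br)ccc2OCc2ccccc2)c(-c2ccc(OCc3ccccc3)cc2)oc2cc(O)cc(O)c12 | intermediate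
11 | 3-[2-(benzyloxy)-5-bromophenyl]-2-[4-(benzyloxy)phenyl]-5-hydroxy-7-methoxychromen-4-one | COc1cc(O)c2c(=O)c(-c3cc(Br)ccc3OCc3ccccc3)c(-c3ccc(OCc4ccccc4)cc3)oc2c1 | intermediate
12 | 5-(benzyloxy)-3-[2-(benzyloxy)-5-bromophenyl]-2-[4-(benzyloxy)phenyl]-7-methoxychromen-4-one | COc1cc(OCc2ccccc2)c2c(=O)c(-c3cc(Br)ccc3OCc3ccccc3)c(-c3ccc(OCc4ccccc4)cc3)oc2c1 | intermediate
13 | 2,4,6-trihydroxyacetophenone | CC(=O)c1c(O)cc(O)cc1O | starting material
14 | 1-[2,4-bis(benzyloxy)-6-hydroxyphenyl]ethanone | CC(=O)c1c(O)cc(OCc2ccccc2)cc1OCc1ccccc1 | intermediate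
15 | 2-acetyl-3,5-bis(benzyloxy)phenyl 4-(benzyloxy)-3-{5-(benzyloxy)-2-[4-(benzyloxy)phenyl]-7-methoxy-4-oxochromen-3-yl}benzoate (not isolated) | COc1cc(OCc2ccccc2)c2c(=O)c(-c3cc(C(=O)Oc4cc(OCc5ccccc5)cc(OCc5ccccc5)c4C(C)=O)ccc3OCc3ccccc3)c(-c3ccc(OCc4ccccc4)cc3)oc2c1 | intermediate
16 | 1-[2,4-bis(benzyloxy)-6-hydroxyphenyl]-3-(4-(benzyloxy)-3-{5-(benzyloxy)-2-[4-(benzyloxy)phenyl]-7-methoxy-4-oxochromen-3-yl}phenyl)propane-1,3-dione (not isolated) | COc1cc(OCc2ccccc2)c2c(=O)c(-c3cc(C(=O)CC(=O)c4c(O)cc(OCc5ccccc5)cc4OCc4ccccc4)ccc3OCc3ccccc3)c(-c3ccc(OCc4ccccc4)cc3)oc2c1 | intermediate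
17 | 5,7-bis(benzyloxy)-2-(4-(benzyloxy)-3-{5-(benzyloxy)-2-[4-(benzyloxy)phenyl]-7-methoxy-4-oxochromen-3-yl}phenyl)chromen-4-one | COc1cc(OCc2ccccc2)c2c(=O)c(-c3cc(-c4cc(=O)c5c(OCc6ccccc6)cc(OCc6ccccc6)cc5o4)ccc3OCc3ccccc3)c(-c3ccc(OCc4ccccc4)cc3)oc2c1 | intermediate
18 | 5,7-dihydroxy-2-{4-hydroxy-3-[5-hydroxy-2-(4-hydroxyphenyl)-7-methoxy-4-oxochromen-3-yl]phenyl}chromen-4-one (CNP0284832.0) | COc1cc(O)c2c(=O)c(-c3cc(-c4cc(=O)c5c(O)cc(O)cc5o4)ccc3O)c(-c3ccc(O)cc3)oc2c1 | target

Total step count: 10. Longest linear sequence: 9 (steps 1–7, 9 and 10; step 8 is a one-step side branch).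

Steps most likely to fail

1. Step 5.
What may go wrong:
- thermal transfer of benzyl groups from the ether oxygens to the very nucleophilic phloroglucinol;
- internal capture of the ketene by the ortho ether oxygen;
- hydrolysis and decarboxylation, or retro-Claisen cleavage, of the keto ester;
- competing coumarin-type closure.

Fallback (sets out from 13 and 5, comes back at 12): the bond from C3 to its aryl group is made last by cross-coupling and is no longer carried in the keto ester. 13 is methylated at 4-OH, the one hydroxyl not ortho to the acetyl group (Me2SO4, 1 equiv, K2CO3, acetone), to give 1-(2,6-dihydroxy-4-methoxyphenyl)ethanone F1. Mono-benzylation (BnBr, 1 equiv, K2CO3, DMF) gives 1-[2-(benzyloxy)-6-hydroxy-4-methoxyphenyl]ethanone F2. The lithium dianion of F2 (LiN(SiMe3)2, 3 equiv, THF, −78 °C) is acylated by 5 to 1-[2-(benzyloxy)-6-hydroxy-4-methoxyphenyl]-3-[4-(benzyloxy)phenyl]propane-1,3-dione F3. Catalytic p-TsOH in warm toluene dehydrates this to 5-(benzyloxy)-2-[4-(benzyloxy)phenyl]-7-methoxychromen-4-one F4. Lithiation at C3 with LiN(iPr)2 at −78 °C and an I2 quench should give 5-(benzyloxy)-2-[4-(benzyloxy)phenyl]-3-iodo-7-methoxychromen-4-one F5. Suzuki–Miyaura coupling with commercial [2-(benzyloxy)-5-bromophenyl]boronic acid (Pd(PPh3)4, Na2CO3, DME–H2O, 80 °C) is selective for the carbon–iodine bond over the carbon–bromine bond and leads to 12.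

2. Step 9.
What may go wrong:
- hydrolytic interception of the acylpalladium species by the water that ring closure releases;
- a slow acyl shift next to the 6-benzyloxy group;
- a stall at the open diketone stage.

Fallback (sets out from 12, comes back at 17): the palladium chemistry is separated from the ring construction, and the flavone is built by the classical stepwise acyl-transfer route with an acid-promoted closure. Hydroxycarbonylation of 12 (Pd(OAc)2, Xantphos, CO 1 atm, H2O, Et3N, dioxane, 100 °C) gives 4-(benzyloxy)-3-{5-(benzyloxy)-2-[4-(benzyloxy)phenyl]-7-methoxy-4-oxochromen-3-yl}benzoic acid F6. Steglich esterification with 14 (EDC, DMAP, CH2Cl2) gives 15, now isolated. Baker–Venkataraman rearrangement (LiN(SiMe3)2, THF, −78 to 0 °C) gives 16. Catalytic p-TsOH in toluene at 90 °C closes it to 17. Partial loss of a peri benzyl group at this stage would be harmless, because step 10 removes them all.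

3. Step 4.
What may go wrong:
- O-acylation of the enolate or of the product enolate;
- proton transfer between product and unreacted enolate, which lowers conversion of the ortho-substituted arylacetate.

Fallback (sets out from 4, comes back at 6): the acyl chloride is replaced by an aldehyde and the oxidation level is adjusted afterwards. The lithium enolate of 4 (LiN(iPr)2, THF, −78 °C) adds to commercial 4-(benzyloxy)benzaldehyde to give ethyl 2-[2-(benzyloxy)-5-bromophenyl]-3-[4-(benzyloxy)phenyl]-3-hydroxypropanoate F7 (racemic mixture of diastereomers, of no consequence). Dess–Martin periodinane in CH2Cl2 oxidises it to 6.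

Further compounds
F1 | step 5 | 1-(2,6-dihydroxy-4-methoxyphenyl)ethanone | CC(=O)c1c(O)cc(OC)cc1O
F2 | step 5 | 1-[2-(benzyloxy)-6-hydroxy-4-methoxyphenyl]ethanone | CC(=O)c1c(O)cc(OC)cc1OCc1ccccc1
F3 | step 5 | 1-[2-(benzyloxy)-6-hydroxy-4-methoxyphenyl]-3-[4-(benzyloxy)phenyl]propane-1,3-dione | O=C(CC(=O)c1c(O)cc(OC)cc1OCc1ccccc1)c1ccc(OCc2ccccc2)cc1
F4 | step 5 | 5-(benzyloxy)-2-[4-(benzyloxy)phenyl]-7-methoxychromen-4-one | COc1cc(OCc2ccccc2)c2c(=O)cc(-c3ccc(OCc4ccccc4)cc3)oc2c1
F5 | step 5 | 5-(benzyloxy)-2-[4-(benzyloxy)phenyl]-3-iodo-7-methoxychromen-4-one | COc1cc(OCc2ccccc2)c2c(=O)c(I)c(-c3ccc(OCc4ccccc4)cc3)oc2c1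
F6 | step 9 | 4-(benzyloxy)-3-{5-(benzyloxy)-2-[4-(benzyloxy)phenyl]-7-methoxy-4-oxochromen-3-yl}benzoic acid | COc1cc(OCc2ccccc2)c2c(=O)c(-c3cc(C(=O)O)ccc3OCc3ccccc3)c(-c3ccc(OCc4ccccc4)cc3)oc2c1
F7 | step 4 | ethyl 2-[2-(benzyloxy)-5-bromophenyl]-3-[4-(benzyloxy)phenyl]-3-hydroxypropanoate (racemic mixture of diastereomers) | CCOC(=O)C(C(O)c1ccc(OCc2ccccc2)cc1)c1cc(Br)ccc1OCc1ccccc1
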